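The rate constants were drawn at random within sensible limits; the rest is arithmetic.

A second-order constant, counted per molar per second, becomes a pure number once it is multiplied by a concentration and a time, and that number is what I carry through this flask.

starting material 0.010 M; solid reagent 1.00 equiv; time 5.0 min

    starting material + coupling partner → intermediate + by-product (k1 = 1.8 M⁻¹ s⁻¹)
    solid reagent ⇌ coupling partner, rate k2*(cs2 - [coupling partner]) while solid is left; crystals form when [coupling partner] > cs2 (cs2 = 5.3 mM, k2 = 0.041 s⁻¹)
    intermediate → product (k3 = 0.014 s⁻¹)

- solid, in amounts per volume of the solution: solid reagent
- at the start none of the solid reagent is in solution
- run time (flask): 5.0 min

- amount of product at 5.0 min, in percent of the starting material charged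
- the change that raises the amount of product at 5.0 min, in percent of the starting material charged most ("none" if none brings more than 2 percentage points) (noon / summer / none)
- amount of product at 5.0 min, in percent of the starting material charged, after noon

- noon: doubling the dissolution coefficient of step 2, all else as stated
- summer: doubling the solubility in step 2, all else as stated

While solid reagent lasts in this flask, I hold c(coupling partner) at the level where dissolving matches step 1 at the charged starting material, 3.68 mM. That makes the starting material decay pseudo-first-order until it meets this level; after that, with 1.00 equiv, the two fall together. Each intermediate lives 71.4 s, so I read the clock that much before the end, which gives 4.11. The feed stretch adds 0.00314. Their sum is 4.12, the thinning number: the factor by which starting material has thinned one lifetime before the end. Whatever has gone by then I count as product, so y is 75.7%.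

Is one number enough? The level in this flask settles in 16.9 s, far less than the run time, but a sharp shift is a rough picture of the intermediate. With the same number, noon gives 4.50 and summer 5.06, so I choose summer, with 77.8% after noon.

The forecast gives 72% (68% to 76%), 75% (71% to 79%) after noon and summer as best, holding that “the late second-order tail limits both”.

The flask gives 71.7%, 74.2% after noon, and summer as best, with 4.6 percentage points against 2.5 points. At 5.00 min this flask holds 9.43% as intermediate. My number, taken without the shift, is 5.40, so my reckoning places 5.8 points in intermediate, and my y stands 4 points above the flask's.

In the neighbour flask with 0.0060 M of starting material, the feed term grows and the number becomes 3.39, which gives 70.5% product. The computed neighbour gives 66.1%.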